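The synthesis rests on the O1–C8a disconnection of the epicatechin pyran ring F (O1, C2, C3, C4, C4a, C8a). C8a lies between C8 (interflavan bond) and C4a (C4H2 arm) and is meta to O5 and O7. A fluorine placed on C8a, absent from the target, therefore directs both ortho-metalations that attach these two carbon arms. It also keeps ring D out of o-quinone methide formation, and it finally leaves. The key step is an intramolecular SNAr of a benzylic potassium alkoxide on this fluoroarene. It closes the last ring with retention at C2: an acyclic syn-(1R,2R) 2-benzyloxy alcohol becomes the 2,3-cis flavan-3-ol, and the 4→8 regiochemistry is fixed by construction.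

Key step: step 8

Remark on numbering: flavan numbering is used for each unit. The upper unit has rings A (benzo), B (4-oxyphenyl) and C (pyran), with atoms marked u (C2u, C4u). The lower unit has rings D (benzo), E (3,4-dioxyphenyl) and F (pyran), with atoms unmarked. ArD = 4,6-bis(benzyloxy)-2-fluoro-3-[(2S,4S)-7-(benzyloxy)-2-(4-benzyloxyphenyl)chroman-4-yl]phenyl.

Assumption: the sense of induction of the chiral acid in step 3 must be found by experiment. Compounds 1, 2, 4, 7, 10 and 16 are taken as commercial.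

Step 1
Reactants: 1 5-fluorobenzene-1,3-diol; 2 benzyl bromide
Product: 3 1,3-bis(benzyloxy)-5-fluorobenzene
Conditions: BnBr (2.2 equiv), K2CO3, DMF, 60 °C
Reagents that add atoms: benzyl bromide (2), BrCc1ccccc1
Why: Williamson ether synthesis at both phenols, while the C–F bond of the unactivated arene is inert to carbonate.

Step 2
Reactants: 3 1,3-bis(benzyloxy)-5-fluorobenzene; 4 4-(benzyloxy)-2-hydroxybenzaldehyde
Product: 6 racemic 5-(benzyloxy)-2-{[2,4-bis(benzyloxy)-6-fluorophenyl](hydroxy)methyl}phenol, via aryllithium 5 (not isolated)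
Conditions: 3 (2.2 equiv), n-BuLi, THF, −78 °C; then 4, −78 °C; H2O quench at −78 °C
Reagents that add atoms: 4-(benzyloxy)-2-hydroxybenzaldehyde (4), O=Cc1ccc(OCc2ccccc2)cc1O
Why: Directed ortho-metalation followed by 1,2-addition: fluorine and the flanking benzyloxy group make the C–H between them the most acidic site of 3, the o-fluoroaryllithium is stable at −78 °C, the first equivalent only deprotonates the phenol of 4, and the new carbinol centre may be racemic because it becomes planar in step 3.

Step 3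
Reactants: 6 racemic diaryl carbinol; 7 1-(benzyloxy)-4-ethenylbenzene
Product: 9 (2S,4S)-7-(benzyloxy)-2-[4-(benzyloxy)phenyl]-4-[2,4-bis(benzyloxy)-6-fluorophenyl]chromane (2,4-cis), via o-quinone methide 8 (not isolated)
Conditions: 3,3′-bis(2,4,6-triisopropylphenyl)-H8-BINOL N-triflylphosphoramide (10 mol %, as whichever enantiomer delivers 2S,4S), 7 (2 equiv), 4 Å MS, toluene, −20 °C
Reagents that add atoms: 1-(benzyloxy)-4-ethenylbenzene (7), C=Cc1ccc(OCc2ccccc2)cc1
Why: Chiral Brønsted acid catalysed dehydration to o-quinone methide 8 and inverse-electron-demand hetero-Diels–Alder reaction with the electron-rich styrene is a known enantioselective route to 2,4-diarylchromanes: the endo approach of the styrene aryl group sets the 2,4-cis relation, the chiral counter-anion bound to the o-quinone methide oxygen chooses the face and thus 2S,4S, and only ring A can form the o-quinone methide because ring D carries F where a phenol would be.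

Step 4
Reactants: 9 (2S,4S)-4-(fluoroaryl)flavan; 10 methyl (2R)-oxirane-2-carboxylate
Product: 13 methyl (2R)-3-ArD-2-hydroxypropanoate, via aryllithium 11 (not isolated), via arylmagnesium bromide 12 (not isolated)
Conditions: n-BuLi, THF, −78 °C; MgBr2·OEt2, −78 → −30 °C; CuI (15 mol %), 10 (1.5 equiv), −30 → 0 °C; aqueous work-up
Reagents that add atoms: methyl (2R)-oxirane-2-carboxylate (10), COC(=O)[C@H]1CO1
Why: A second directed ortho-metalation at the only C–H left next to fluorine, Li-to-Mg exchange to stop aryne formation, and copper-catalysed SN2 opening of the glycidic ester at its CH2 terminus make the C4a–C4 bond, and the untouched stereocentre of 10 becomes C3 (R).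

Step 5
Reactants: 13 methyl (2R)-3-ArD-2-hydroxypropanoate; 2 benzyl bromide
Product: 14 methyl (2R)-2-(benzyloxy)-3-ArD-propanoate
Conditions: BnBr, Ag2O, 4 Å MS, CH2Cl2, rt, dark
Reagents that add atoms: benzyl bromide (2), BrCc1ccccc1
Why: Silver(I) oxide mediated Williamson etherification, whose non-basic medium does not enolise the α-oxy ester, masks O3 so that it cannot compete as nucleophile in step 8 and can act as chelating group in step 7.

Step 6
Reactants: 14 methyl (2R)-2-(benzyloxy)-3-ArD-propanoate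
Product: 15 (2R)-2-(benzyloxy)-3-ArD-propanal
Conditions: DIBAL-H (1.1 equiv), CH2Cl2, −78 °C; Rochelle salt work-up
Reagents that add atoms: none
Why: Partial ester reduction with DIBAL-H works because the α-alkoxy-chelated tetrahedral aluminium hemiacetal survives at −78 °C and releases the configurationally intact aldehyde only on work-up.

Step 7
Reactants: 15 (2R)-2-(benzyloxy)-3-ArD-propanal; 16 4-bromo-1,2-bis(benzyloxy)benzene
Product: 18 (1R,2R)-2-(benzyloxy)-1-[3,4-bis(benzyloxy)phenyl]-3-ArD-propan-1-ol, via Grignard reagent 17 (not isolated)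
Conditions: 16, Mg, THF → 17; 15, MgBr2·OEt2 (2 equiv), CH2Cl2, −78 °C, then 17
Reagents that add atoms: 4-bromo-1,2-bis(benzyloxy)benzene (16, as 17), Brc1ccc(OCc2ccccc2)c(OCc2ccccc2)c1
Why: Chelation-controlled Grignard addition (Cram chelate model): magnesium bridges the aldehyde oxygen and the α-benzyloxy oxygen, the aryl group attacks from the side of the α-hydrogen, and the new carbinol centre (future C2) is set R, syn to C3.

Step 8
Reactants: 18 (1R,2R)-2-(benzyloxy)-1-[3,4-bis(benzyloxy)phenyl]-3-ArD-propan-1-ol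
Product: 20 (2R,3R)-3,5,7-tris(benzyloxy)-2-[3,4-bis(benzyloxy)phenyl]-8-[(2S,4S)-7-(benzyloxy)-2-(4-benzyloxyphenyl)chroman-4-yl]chromane, via potassium alkoxide 19 (not isolated)
Conditions: KHMDS (1.2 equiv), 18-crown-6, THF–DMPU, 0 → 60 °C
Reagents that add atoms: none
Why: KHMDS turns 18 into potassium alkoxide 19, whose C2–O− attacks C8a of ring D and expels fluoride by addition–elimination through a Meisenheimer-type (or concerted) transition state. The closest known reaction is the intramolecular SNAr pyran closure of 3,5-dialkoxyfluorobenzenes used for 2,3-cis flavan-3-ols. Ring F (O1, C2, C3, C4, C4a, C8a) closes in the 6-exo-trig mode at an aromatic carbon by forming O1–C8a. No stereocentre is made or broken: since the C2–O bond stays intact, the syn-(1R,2R) array of 18 passes with retention into the 2,3-cis (2R,3R) ring, whereas closures through a benzylic cation at C2 would favour the trans isomer. Reactivity comes from the position of C8a meta to O5 and O7, whose lone pairs are not conjugated with the reacting carbon and whose inductive pull stabilises the charge building up on C8, C4a and C6. Selectivity is built into 18: O3 is benzylated (no competing five-membered closure), there is a single C–F bond, both carbons ortho to it are substituted (no aryne), and its place between C8 and C4a makes the 4→8 isomer the only possible product.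

Step 9
Reactants: 20 heptabenzyl ether
Product: 21 (2R,3R)-2-(3,4-dihydroxyphenyl)-8-[(2S,4S)-7-hydroxy-2-(4-hydroxyphenyl)chroman-4-yl]chromane-3,5,7-triol (target)
Conditions: H2 (1 atm), Pd(OH)2/C, THF–MeOH–H2O, rt
Reagents that add atoms: none
Why: Catalytic hydrogenolysis of all seven benzyl ethers over Pearlman's catalyst under neutral conditions, the standard last step for benzylated flavan-3-ol oligomers, leaves the cyclic C2–O1 bonds, the C4u–C8 bond and all four stereocentres untouched.

Compound list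
1 | 5-fluorobenzene-1,3-diol | Oc1cc(O)cc(F)c1 | starting material
2 | benzyl bromide | BrCc1ccccc1 | starting material
3 | 1,3-bis(benzyloxy)-5-fluorobenzene | Fc1cc(OCc2ccccc2)cc(OCc2ccccc2)c1 | intermediate
4 | 4-(benzyloxy)-2-hydroxybenzaldehyde | O=Cc1ccc(OCc2ccccc2)cc1O | starting material
5 | [2,4-bis(benzyloxy)-6-fluorophenyl]lithium (not isolated) | [Li]c1c(F)cc(OCc2ccccc2)cc1OCc1ccccc1 | intermediate
6 | racemic 5-(benzyloxy)-2-{[2,4-bis(benzyloxy)-6-fluorophenyl](hydroxy)methyl}phenol | OC(c1ccc(OCc2ccccc2)cc1O)c1c(F)cc(OCc2ccccc2)cc1OCc1ccccc1 | intermediate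
7 | 1-(benzyloxy)-4-ethenylbenzene | C=Cc1ccc(OCc2ccccc2)cc1 | starting material
8 | 3-(benzyloxy)-6-[2,4-bis(benzyloxy)-6-fluorobenzylidene]cyclohexa-2,4-dien-1-one, o-quinone methide (not isolated) | O=C1C=C(OCc2ccccc2)C=CC1=Cc1c(F)cc(OCc2ccccc2)cc1OCc1ccccc1 | intermediate
9 | (2S,4S)-7-(benzyloxy)-2-[4-(benzyloxy)phenyl]-4-[2,4-bis(benzyloxy)-6-fluorophenyl]chromane | c5ccccc5COc1ccc([C@@H]2C[C@H](c3c(OCc5ccccc5)cc(OCc5ccccc5)cc3F)c3ccc(OCc4ccccc4)cc3O2)cc1 | intermediate
10 | methyl (2R)-oxirane-2-carboxylate | COC(=O)[C@H]1CO1 | starting material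
11 | ArD-lithium, 9 lithiated between F and OBn of ring D (not isolated) | c5ccccc5COc1ccc([C@@H]2C[C@H](c3c(OCc5ccccc5)cc(OCc5ccccc5)c([Li])c3F)c3ccc(OCc4ccccc4)cc3O2)cc1 | intermediate
12 | ArD-magnesium bromide (not isolated) | c5ccccc5COc1ccc([C@@H]2C[C@H](c3c(OCc5ccccc5)cc(OCc5ccccc5)c([Mg]Br)c3F)c3ccc(OCc4ccccc4)cc3O2)cc1 | intermediate
13 | methyl (2R)-3-ArD-2-hydroxypropanoate | c5ccccc5COc1ccc([C@@H]2C[C@H](c3c(OCc5ccccc5)cc(OCc5ccccc5)c(C[C@@H](O)C(=O)OC)c3F)c3ccc(OCc4ccccc4)cc3O2)cc1 | intermediate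
14 | methyl (2R)-2-(benzyloxy)-3-ArD-propanoate | c5ccccc5COc1ccc([C@@H]2C[C@H](c3c(OCc5ccccc5)cc(OCc5ccccc5)c(C[C@@H](OCc5ccccc5)C(=O)OC)c3F)c3ccc(OCc4ccccc4)cc3O2)cc1 | intermediate
15 | (2R)-2-(benzyloxy)-3-ArD-propanal | c5ccccc5COc1ccc([C@@H]2C[C@H](c3c(OCc5ccccc5)cc(OCc5ccccc5)c(C[C@@H](OCc5ccccc5)C=O)c3F)c3ccc(OCc4ccccc4)cc3O2)cc1 | intermediate
16 | 4-bromo-1,2-bis(benzyloxy)benzene | Brc1ccc(OCc2ccccc2)c(OCc2ccccc2)c1 | starting material
17 | [3,4-bis(benzyloxy)phenyl]magnesium bromide (not isolated) | Br[Mg]c1ccc(OCc2ccccc2)c(OCc2ccccc2)c1 | intermediate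
18 | (1R,2R)-2-(benzyloxy)-1-[3,4-bis(benzyloxy)phenyl]-3-ArD-propan-1-ol | c5ccccc5COc1ccc([C@@H]2C[C@H](c3c(OCc5ccccc5)cc(OCc5ccccc5)c(C[C@@H](OCc5ccccc5)[C@H](O)c5ccc(OCc6ccccc6)c(OCc6ccccc6)c5)c3F)c3ccc(OCc4ccccc4)cc3O2)cc1 | intermediate
19 | potassium alkoxide of 18 (not isolated) | [K+].c5ccccc5COc1ccc([C@@H]2C[C@H](c3c(OCc5ccccc5)cc(OCc5ccccc5)c(C[C@@H](OCc5ccccc5)[C@H]([O-])c5ccc(OCc6ccccc6)c(OCc6ccccc6)c5)c3F)c3ccc(OCc4ccccc4)cc3O2)cc1 | intermediate
20 | (2R,3R)-3,5,7-tris(benzyloxy)-2-[3,4-bis(benzyloxy)phenyl]-8-[(2S,4S)-7-(benzyloxy)-2-(4-benzyloxyphenyl)chroman-4-yl]chromane | c5ccccc5COc1ccc([C@@H]2C[C@H](c3c(OCc5ccccc5)cc(OCc5ccccc5)c4c3O[C@H](c3ccc(OCc5ccccc5)c(OCc5ccccc5)c3)[C@H](OCc3ccccc3)C4)c3ccc(OCc4ccccc4)cc3O2)cc1 | intermediate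
21 | (2R,3R)-2-(3,4-dihydroxyphenyl)-8-[(2S,4S)-7-hydroxy-2-(4-hydroxyphenyl)chroman-4-yl]chromane-3,5,7-triol | Oc1ccc([C@@H]2C[C@H](c3c(O)cc(O)c4c3O[C@H](c3ccc(O)c(O)c3)[C@H](O)C4)c3ccc(O)cc3O2)cc1 | target

Total step count: 9. Longest linear sequence: 9 (1 → 3 → 6 → 9 → 13 → 14 → 15 → 18 → 20 → 21).

Steps most likely to fail

Step 8. The displacement may stall because the alkoxide has to attack a fluorine-bearing carbon flanked by two ortho substituents on an electron-rich ring. Forcing conditions may then lead to base-induced loss or rearrangement of benzyl ethers. The fallback sets out from 18 and comes back at 20. It replaces nucleophilic substitution by C–F metalation and oxidative C–O coupling. Nickel/copper-catalysed defluoroborylation (Ni(cod)2, PCy3, CuI, CsF, B2pin2, toluene, 80 °C) should give the pinacol arylboronate F1. An intramolecular Chan–Lam etherification (Cu(OAc)2, DMAP, 4 Å MS, O2) should then form the same O1–C8a bond, again without touching the C2–O bond, so the 2,3-cis relation is kept.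

Step 3. Facial selectivity may be poor because the twisted, doubly ortho-substituted aryl group on the o-quinone methide lies outside the usual substrate range. The acid may also oligomerise the styrene. The fallback sets out from 3 (as aryllithium 5) and comes back at 9. It sets C2u first and derives C4u from it.
- 7-Hydroxychromone is benzylated with 2 (K2CO3, DMF) to 7-(benzyloxy)chromone F2.
- Palladium(II)/pyridine-oxazoline-catalysed asymmetric conjugate addition of 4-(benzyloxy)phenylboronic acid gives the (2S)-flavanone F3.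
- Aryllithium 5 is added at −78 °C to F3 precomplexed with LaCl3·2LiCl, which suppresses enolisation and retro-oxa-Michael opening, to give the tertiary alcohol F4.
- Ionic hydrogenation (Et3SiH, TFA, CH2Cl2, −78 → −20 °C) delivers hydride to the 4-aryl benzylic cation on the face anti to the 2-aryl group, which should give 2,4-cis 9.

Step 4. Four things may go wrong:
- The second lithiation may be incomplete.
- Benzylic deprotonation may compete with it.
- The o-fluoroaryl metal may lose fluoride on warming.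
- The aryl metal may attack the ester instead of the epoxide.

The fallback sets out from 11 and comes back at 15. It uses an ester-free epoxide at −78 °C and reaches the aldehyde from the alcohol oxidation level.
- 11 with BF3·OEt2 and tert-butyldimethylsilyl (R)-glycidyl ether gives the secondary alcohol F5.
- NaH and 2 give the benzyl ether F6.
- TBAF gives the primary alcohol F7.
- Dess–Martin oxidation gives 15.

Further compounds
F1 | step 8 | (1R,2R)-2-(benzyloxy)-1-[3,4-bis(benzyloxy)phenyl]-3-aryl-propan-1-ol in which the fluorine of ArD is replaced by a pinacolboronate group | c5ccccc5COc1ccc([C@@H]2C[C@H](c3c(OCc5ccccc5)cc(OCc5ccccc5)c(C[C@@H](OCc5ccccc5)[C@H](O)c5ccc(OCc6ccccc6)c(OCc6ccccc6)c5)c3B7OC(C)(C)C(C)(C)O7)c3ccc(OCc4ccccc4)cc3O2)cc1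
F2 | step 3 | 7-(benzyloxy)-4H-chromen-4-one | O=c1ccoc2cc(OCc3ccccc3)ccc12
F3 | step 3 | (2S)-7-(benzyloxy)-2-[4-(benzyloxy)phenyl]chroman-4-one | c5ccccc5COc1ccc([C@@H]2CC(=O)c3ccc(OCc4ccccc4)cc3O2)cc1
F4 | step 3 | (2S)-7-(benzyloxy)-2-[4-(benzyloxy)phenyl]-4-[2,4-bis(benzyloxy)-6-fluorophenyl]chroman-4-ol (either C4 epimer) | c5ccccc5COc1ccc([C@@H]2CC(O)(c3c(OCc5ccccc5)cc(OCc5ccccc5)cc3F)c3ccc(OCc4ccccc4)cc3O2)cc1
F5 | step 4 | (2R)-1-ArD-3-[(tert-butyldimethylsilyl)oxy]propan-2-ol | c5ccccc5COc1ccc([C@@H]2C[C@H](c3c(OCc5ccccc5)cc(OCc5ccccc5)c(C[C@@H](O)CO[Si](C)(C)C(C)(C)C)c3F)c3ccc(OCc4ccccc4)cc3O2)cc1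
F6 | step 4 | (2R)-2-(benzyloxy)-3-ArD-propyl tert-butyldimethylsilyl ether | c5ccccc5COc1ccc([C@@H]2C[C@H](c3c(OCc5ccccc5)cc(OCc5ccccc5)c(C[C@@H](OCc5ccccc5)CO[Si](C)(C)C(C)(C)C)c3F)c3ccc(OCc4ccccc4)cc3O2)cc1
F7 | step 4 | (2R)-2-(benzyloxy)-3-ArD-propan-1-ol | c5ccccc5COc1ccc([C@@H]2C[C@H](c3c(OCc5ccccc5)cc(OCc5ccccc5)c(C[C@@H](OCc5ccccc5)CO)c3F)c3ccc(OCc4ccccc4)cc3O2)cc1
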